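**Plan**

Labels: ring A is the 3,4-dimethoxyphenyl ring, C7 the carbinol carbon, C8 the ether carbon, C9 the methyl carbon, and ring B the 2-methoxy-4-(methoxycarbonyl)phenoxy ring.
Retrosynthesis: cut the ring B–CO2Me bond (back to an aryl bromide), then the C8–H and C9–H bonds (back to a C8=C9 enol ether), then C8=C9 (back to an aryl ester carbonyl at C8), then the acyl C8–O bond to the ring B phenol, and last the ring A–C7 bond (veratrole and an oxalyl half-ester chloride).
Enabling feature: C8 carries the ring B aryloxy oxygen, carbinol C7 and methyl C9. This is the skeleton of a ring B aryl ester of ring A mandelic acid with C=O turned into C=CH2 and then CH–CH3, so the 1-aryloxyvinyl group next to the free C7 hydroxyl is a 2-substituted allylic alcohol that cationic rhodium can bind through both groups.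
Forward: no ring is formed. The chain is joined ring A–C7 (Friedel–Crafts), then C8–O–ring B (esterification), then C8=C9 (titanium methylenation); the alkene is saturated and the ring B ester carbon is added last by carbonylation.
Stereochemistry: C7 (S) comes from catalyst-controlled transfer hydrogenation of the aryl keto ester; C8 (S) is relayed from C7 by hydroxyl-directed hydrogenation, giving the threo (7S,8S) pair.

Key step: step 8

Assumption: in step 2 the sense of induction is taken to follow the usual aryl ketone model for Ru/TsDPEN catalysts (ring A against the arene ligand), which assigns the (R,R) ligand to the (S) carbinol; should the opposite sense hold, the (S,S) ligand takes its place.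
Abbreviations: TsDPEN = N-tosyl-1,2-diphenylethylenediamine, nbd = norbornadiene, dppb = 1,4-bis(diphenylphosphino)butane, TBS = tert-butyldimethylsilyl, Cp = cyclopentadienyl.

**Route**

Step 1
Reactants: 1 veratrole (1,2-dimethoxybenzene); 2 methyl chlorooxoacetate
Product: 3 methyl 2-(3,4-dimethoxyphenyl)-2-oxoacetate
Conditions: AlCl3, CH2Cl2, 0 °C
Reagents that add atoms: none
Why: Friedel–Crafts acylation by the acid chloride end of the oxalyl half-ester should go para to one methoxy group and stop after one acylation because the keto ester deactivates the ring.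

Step 2
Reactants: 3 methyl 2-(3,4-dimethoxyphenyl)-2-oxoacetate
Product: 4 methyl (2S)-2-(3,4-dimethoxyphenyl)-2-hydroxyacetate
Conditions: RuCl[(R,R)-TsDPEN](p-cymene) (1 mol %), HCO2H/Et3N (5:2), DMF, 25 °C
Reagents that add atoms: none
Why: Noyori asymmetric transfer hydrogenation of the activated aryl ketone, in which the Ru–H/N–H pair of the (R,R) catalyst transfers hydrogen to the carbonyl face fixed by the contact of ring A with the η6-cymene, should set C7 as (S).

Step 3
Reactants: 4 methyl (2S)-2-(3,4-dimethoxyphenyl)-2-hydroxyacetate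
Product: 5 methyl (2S)-2-[(tert-butyldimethylsilyl)oxy]-2-(3,4-dimethoxyphenyl)acetate
Conditions: TBSCl, imidazole, DMF, 25 °C
Reagents that add atoms: tert-butyldimethylsilyl chloride, CC(C)(C)[Si](C)(C)Cl
Why: Silylation of the secondary alcohol with the imidazole-activated silyl chloride is standard, leaves C7 untouched and removes the free hydroxyl that would self-acylate in step 5 and consume titanium reagent in step 6.

Step 4
Reactants: 5 methyl (2S)-2-[(tert-butyldimethylsilyl)oxy]-2-(3,4-dimethoxyphenyl)acetate
Product: 7 (2S)-2-[(tert-butyldimethylsilyl)oxy]-2-(3,4-dimethoxyphenyl)acetic acid, via lithium carboxylate 6 (not isolated)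
Conditions: LiOH·H2O, THF/H2O, 0 °C; then 1 M HCl to pH 3–4, 0 °C
Reagents that add atoms: lithium hydroxide, [Li+].[OH-]
Why: Saponification by acyl–oxygen cleavage with LiOH at 0 °C should be faster than enolisation of the α-silyloxy ester, so C7 stays (S), and the TBS ether tolerates cold hydroxide and a short mild acidification.

Step 5
Reactants: 7 (2S)-2-[(tert-butyldimethylsilyl)oxy]-2-(3,4-dimethoxyphenyl)acetic acid; 8 4-bromo-2-methoxyphenol
Product: 9 4-bromo-2-methoxyphenyl (2S)-2-[(tert-butyldimethylsilyl)oxy]-2-(3,4-dimethoxyphenyl)acetate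
Conditions: DCC, DMAP (0.1 equiv), CH2Cl2, 0 °C
Reagents that add atoms: none
Why: Steglich esterification through the O-acylisourea and the acylpyridinium ion should acylate the phenol at 0 °C, where the small amount of DMAP leaves little room for ketene formation or enolisation at C7.

Step 6
Reactants: 9 4-bromo-2-methoxyphenyl (2S)-2-[(tert-butyldimethylsilyl)oxy]-2-(3,4-dimethoxyphenyl)acetate
Product: 10 tert-butyl{[(1S)-2-(4-bromo-2-methoxyphenoxy)-1-(3,4-dimethoxyphenyl)prop-2-en-1-yl]oxy}dimethylsilane
Conditions: Cp2TiMe2, toluene/THF, 65 °C, dark; filtration through basic alumina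
Reagents that add atoms: dimethyltitanocene (Cp2TiMe2), C[Ti](C)(C1C=CC=C1)C1C=CC=C1
Why: Petasis methylenation, in which Cp2Ti=CH2 formed by thermal loss of methane adds to the ester carbonyl and the oxatitanacyclobutane collapses to the 1-aryloxyvinyl group and Cp2Ti=O, is established for aryl esters, meets only one ester here and is neither basic nor acidic, so C7, the silyl ether and the aryl bromide should persist.

Step 7
Reactants: 10 tert-butyl{[(1S)-2-(4-bromo-2-methoxyphenoxy)-1-(3,4-dimethoxyphenyl)prop-2-en-1-yl]oxy}dimethylsilane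
Product: 11 (1S)-2-(4-bromo-2-methoxyphenoxy)-1-(3,4-dimethoxyphenyl)prop-2-en-1-ol
Conditions: TBAF, THF, 0 °C; water work-up, chromatography on Et3N-treated silica
Reagents that add atoms: none
Why: Fluoride-induced cleavage of the Si–O bond runs under mildly basic conditions that the acid-labile aryl enol ether tolerates and does not touch the C7–O bond, so the (S) configuration is kept.

Step 8
Reactants: 11 (1S)-2-(4-bromo-2-methoxyphenoxy)-1-(3,4-dimethoxyphenyl)prop-2-en-1-ol
Product: 12 (1S,2S)-2-(4-bromo-2-methoxyphenoxy)-1-(3,4-dimethoxyphenyl)propan-1-ol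
Conditions: [Rh(nbd)(dppb)]BF4 (10 mol %), H2 (50 bar), CH2Cl2, 25 °C
Reagents that add atoms: none
Why: Hydrogen removes norbornadiene from the precatalyst and the cationic monovalent rhodium diphosphine fragment then binds the C7 hydroxyl and the C8=C9 alkene of 11 together, after which oxidative addition of H2, migratory insertion and reductive elimination form the C9–H and C8–H bonds on the metal-bound face. The closest known reaction type is the hydroxyl-directed hydrogenation of 2-substituted allylic alcohols such as 2-methylene-3-hydroxy esters by cationic rhodium diphosphine complexes, applied here to an alkene whose 2-substituent is an aryloxy group. No ring is closed and no skeletal bond is made. The new C8 stereocentre is controlled by the C7 (S) carbinol through the chelate: the conformer that reacts keeps the C7–H bond close to the alkene plane on the side of the ring B oxygen, which avoids allylic 1,2-strain between ring A and the aryloxy group, so hydrogen is delivered to C8 from the hydroxyl-bearing face and hydroxyl and aryloxy come out syn along the zigzag C9–C8–C7–ring A, which is the threo (1S,2S) isomer. The step needs facial selectivity, secured by the free C7 hydroxyl as the only good donor next to the alkene, and chemoselectivity (no double-bond migration towards C7, no hydrolysis of the enol ether, no C–Br cleavage), secured by high hydrogen pressure, dry non-acidic CH2Cl2 and a homogeneous catalyst that leaves aryl bromides alone.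

Step 9
Reactants: 12 (1S,2S)-2-(4-bromo-2-methoxyphenoxy)-1-(3,4-dimethoxyphenyl)propan-1-ol
Product: 13 methyl 4-{[(1S,2S)-1-(3,4-dimethoxyphenyl)-1-hydroxypropan-2-yl]oxy}-3-methoxybenzoate
Conditions: Pd(OAc)2 (5 mol %), 1,1'-bis(diphenylphosphino)ferrocene (10 mol %), CO (5 bar), Et3N, MeOH/DMF, 80 °C
Reagents that add atoms: carbon monoxide, [C-]#[O+]; methanol, CO
Why: Palladium-catalysed methoxycarbonylation (oxidative addition of the aryl bromide to zerovalent palladium formed in the flask, CO insertion, methanolysis of the acylpalladium) should give the methyl ester, with methanol in large excess outcompeting the hindered secondary hydroxyl and neither stereocentre taking part.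

**Compound list**

1 | veratrole (1,2-dimethoxybenzene) | COc1ccccc1OC | starting material
2 | methyl chlorooxoacetate | COC(=O)C(=O)Cl | starting material
3 | methyl 2-(3,4-dimethoxyphenyl)-2-oxoacetate | COC(=O)C(=O)c1ccc(OC)c(OC)c1 | intermediate
4 | methyl (2S)-2-(3,4-dimethoxyphenyl)-2-hydroxyacetate | COC(=O)[C@@H](O)c1ccc(OC)c(OC)c1 | intermediate
5 | methyl (2S)-2-[(tert-butyldimethylsilyl)oxy]-2-(3,4-dimethoxyphenyl)acetate | COC(=O)[C@@H](O[Si](C)(C)C(C)(C)C)c1ccc(OC)c(OC)c1 | intermediate
6 | lithium (2S)-2-[(tert-butyldimethylsilyl)oxy]-2-(3,4-dimethoxyphenyl)acetate (formed in the flask in step 4) | [Li+].[O-]C(=O)[C@@H](O[Si](C)(C)C(C)(C)C)c1ccc(OC)c(OC)c1 | intermediate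
7 | (2S)-2-[(tert-butyldimethylsilyl)oxy]-2-(3,4-dimethoxyphenyl)acetic acid | OC(=O)[C@@H](O[Si](C)(C)C(C)(C)C)c1ccc(OC)c(OC)c1 | intermediate
8 | 4-bromo-2-methoxyphenol | COc1cc(Br)ccc1O | starting material
9 | 4-bromo-2-methoxyphenyl (2S)-2-[(tert-butyldimethylsilyl)oxy]-2-(3,4-dimethoxyphenyl)acetate | COc1cc(Br)ccc1OC(=O)[C@@H](O[Si](C)(C)C(C)(C)C)c1ccc(OC)c(OC)c1 | intermediate
10 | tert-butyl{[(1S)-2-(4-bromo-2-methoxyphenoxy)-1-(3,4-dimethoxyphenyl)prop-2-en-1-yl]oxy}dimethylsilane | COc1cc(Br)ccc1OC(=C)[C@@H](O[Si](C)(C)C(C)(C)C)c1ccc(OC)c(OC)c1 | intermediate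
11 | (1S)-2-(4-bromo-2-methoxyphenoxy)-1-(3,4-dimethoxyphenyl)prop-2-en-1-ol | COc1cc(Br)ccc1OC(=C)[C@@H](O)c1ccc(OC)c(OC)c1 | intermediate
12 | (1S,2S)-2-(4-bromo-2-methoxyphenoxy)-1-(3,4-dimethoxyphenyl)propan-1-ol | COc1cc(Br)ccc1O[C@@H](C)[C@@H](O)c1ccc(OC)c(OC)c1 | intermediate
13 | methyl 4-{[(1S,2S)-1-(3,4-dimethoxyphenyl)-1-hydroxypropan-2-yl]oxy}-3-methoxybenzoate | COC(=O)c1ccc(O[C@@H](C)[C@@H](O)c2ccc(OC)c(OC)c2)c(OC)c1 | target

**Count and risks**

Total step count: 9. Longest linear sequence: 9 steps (1 to 13); phenol 8 is commercial and enters at step 5.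

First, step 8. The hydrogenation may stall on the electron-rich, hindered enol ether. It may lose facial control if the ring B ether oxygens compete with the C7 hydroxyl for rhodium. It may also be overtaken by migration of the double bond towards C7, followed by collapse to the α-aryloxy ketone. The fallback sets out from phenol 8 and rejoins the route at 12; it takes C8 from the chiral pool and sets C7 by 1,2-induction.
- Mitsunobu reaction of 8 with methyl (R)-lactate (PPh3, DIAD, THF, 0 °C, inversion) should give methyl (2S)-2-(4-bromo-2-methoxyphenoxy)propanoate F1.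
- i-PrMgCl and MeNH(OMe)·HCl in THF at −20 °C should convert it into the Weinreb amide (2S)-2-(4-bromo-2-methoxyphenoxy)-N-methoxy-N-methylpropanamide F2.
- 3,4-Dimethoxyphenylmagnesium bromide (THF, 0 °C) should then give the ketone (2S)-2-(4-bromo-2-methoxyphenoxy)-1-(3,4-dimethoxyphenyl)propan-1-one F3.
- Reduction with the bulky, non-chelating hydride KBH(s-Bu)3 (THF, −78 °C) should follow the polar Felkin–Anh model, with the aryloxy group anti to the incoming hydride, and favour the threo alcohol 12.

Second, step 6. The methylenation may fail through expulsion of the ring B phenoxide from the oxatitanacyclobutane (acyl transfer instead of olefination), through slow reaction at the hindered carbonyl, or through erosion of C7 on prolonged heating. The fallback sets out from phenol 8 and rejoins at 11, so the key step is kept; it makes the C8=C9 bond by elimination and sets C7 on a ketone.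
- Williamson alkylation of 8 with 2-bromo-1-(3,4-dimethoxyphenyl)ethan-1-one (K2CO3, acetone) should give 2-(4-bromo-2-methoxyphenoxy)-1-(3,4-dimethoxyphenyl)ethan-1-one F4.
- Aldol addition to formaldehyde (aqueous HCHO, K2CO3, EtOH/acetone) should give racemic 2-(4-bromo-2-methoxyphenoxy)-1-(3,4-dimethoxyphenyl)-3-hydroxypropan-1-one F5.
- Noyori transfer hydrogenation (RuCl[(R,R)-TsDPEN](p-cymene), HCO2H/Et3N) should give (1S)-2-(4-bromo-2-methoxyphenoxy)-1-(3,4-dimethoxyphenyl)propane-1,3-diol F6. Either C2 epimer serves, because C2 becomes sp2.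
- Selective iodination of the primary hydroxyl (I2, PPh3, imidazole, THF, 0 °C) should give (1S)-2-(4-bromo-2-methoxyphenoxy)-1-(3,4-dimethoxyphenyl)-3-iodopropan-1-ol F7.
- E2 loss of HI with DBU (toluene, 80 °C) should give the enol ether 11.

Third, step 5. C7 may lose configuration while the acid is activated, by ketene formation from the O-acylisourea or acylpyridinium ion, or by enolisation of the aryl ester under DMAP. The fallback sets out from keto ester 3 and rejoins at 9; it makes the ester bond to ring B before C7 is a stereocentre.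
- Saponification of 3 (LiOH, THF/H2O) should give lithium 2-(3,4-dimethoxyphenyl)-2-oxoacetate F8 in the flask and, after acidification, 2-(3,4-dimethoxyphenyl)-2-oxoacetic acid F9.
- DCC/DMAP coupling with 8 should give 4-bromo-2-methoxyphenyl 2-(3,4-dimethoxyphenyl)-2-oxoacetate F10.
- Transfer hydrogenation with RuCl[(R,R)-TsDPEN](p-cymene) and HCO2H/Et3N in CH2Cl2 at 0 °C should give 4-bromo-2-methoxyphenyl (2S)-2-(3,4-dimethoxyphenyl)-2-hydroxyacetate F11.
- Silylation with TBSOTf and 2,6-lutidine (CH2Cl2, −78 °C), which avoids a nucleophilic amine that could cleave the aryl ester, should give 9.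

**Further compounds**

F1 | step 8 | methyl (2S)-2-(4-bromo-2-methoxyphenoxy)propanoate | COc1cc(Br)ccc1O[C@@H](C)C(=O)OC
F2 | step 8 | (2S)-2-(4-bromo-2-methoxyphenoxy)-N-methoxy-N-methylpropanamide | COc1cc(Br)ccc1O[C@@H](C)C(=O)N(C)OC
F3 | step 8 | (2S)-2-(4-bromo-2-methoxyphenoxy)-1-(3,4-dimethoxyphenyl)propan-1-one | COc1cc(Br)ccc1O[C@@H](C)C(=O)c1ccc(OC)c(OC)c1
F4 | step 6 | 2-(4-bromo-2-methoxyphenoxy)-1-(3,4-dimethoxyphenyl)ethan-1-one | COc1cc(Br)ccc1OCC(=O)c1ccc(OC)c(OC)c1
F5 | step 6 | 2-(4-bromo-2-methoxyphenoxy)-1-(3,4-dimethoxyphenyl)-3-hydroxypropan-1-one (racemic) | COc1cc(Br)ccc1OC(CO)C(=O)c1ccc(OC)c(OC)c1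
F6 | step 6 | (1S)-2-(4-bromo-2-methoxyphenoxy)-1-(3,4-dimethoxyphenyl)propane-1,3-diol (C2 not defined) | COc1cc(Br)ccc1OC(CO)[C@@H](O)c1ccc(OC)c(OC)c1
F7 | step 6 | (1S)-2-(4-bromo-2-methoxyphenoxy)-1-(3,4-dimethoxyphenyl)-3-iodopropan-1-ol (C2 not defined) | COc1cc(Br)ccc1OC(CI)[C@@H](O)c1ccc(OC)c(OC)c1
F8 | step 5 | lithium 2-(3,4-dimethoxyphenyl)-2-oxoacetate | [Li+].[O-]C(=O)C(=O)c1ccc(OC)c(OC)c1
F9 | step 5 | 2-(3,4-dimethoxyphenyl)-2-oxoacetic acid | OC(=O)C(=O)c1ccc(OC)c(OC)c1
F10 | step 5 | 4-bromo-2-methoxyphenyl 2-(3,4-dimethoxyphenyl)-2-oxoacetate | COc1cc(Br)ccc1OC(=O)C(=O)c1ccc(OC)c(OC)c1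
F11 | step 5 | 4-bromo-2-methoxyphenyl (2S)-2-(3,4-dimethoxyphenyl)-2-hydroxyacetate | COc1cc(Br)ccc1OC(=O)[C@@H](O)c1ccc(OC)c(OC)c1
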